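The noon run, with 0.87 M of coupling partner at 85 °C, read 28% of product at 8.00 min. The spring flask, with 1.3 M at 90 °C, read 27% at 8.00 min. That gap of 1 percentage point is smaller than the scatter of one reading, so these readings show no effect of the two settings moved together.

| setting | spring | noon | flask |
|---|---|---|---|
| substrate | 1 M | 1 M | 1.0 M |
| coupling partner | 1.3 M | 0.87 M | 1.30 M |
| capture agent | 1 M | 1 M | 1.00 M |
| free catalyst | 11 mM | 11 mM | 11 mM |
| temperature | 90 °C | 85 °C | 90 °C |
| remark | the very flask that is asked about, followed so far | run made earlier |  |
| time |  |  | 15 min |

| run | time / min | product / % | substrate / % |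
|---|---|---|---|
| spring | 2.50 | 18 | 83 |
| spring | 5.00 | 22 | 74 |
| spring | 8.00 | 27 | 70 |
| spring | 10.0 | 29 | 68 |
| spring | 12.0 | 31 | 67 |
| spring | 15.0 | 31 | 68 |
| noon | 0.667 | 4 | 94 |
| noon | 1.00 | 6 | 90 |
| noon | 2.00 | 11 | 87 |
| noon | 3.00 | 17 | 82 |
| noon | 5.00 | 21 | 76 |
| noon | 8.00 | 28 | 75 |

(standard deviation of a reading: 1.5 percentage points)

- amber: at 15 min raise the temperature by 25 K, then wait 5.0 min
- ochre: change nothing and wait 5.0 min more
- violet: at 15 min add coupling partner, 50.0% of the amount charged, then wait 5.0 min
- green: at 15 min add free catalyst, 100% of the amount charged, then wait 5.0 min
- blue: at 15 min take out 90% of the product then present, then wait 5.0 min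

- a species is counted by the substrate in it: one spent catalyst counts as two
- removed product is counted in
- steps thought possible: substrate + free catalyst -> catalyst intermediate A; coupling partner + catalyst intermediate A -> catalyst intermediate B; catalyst intermediate B <-> catalyst intermediate C; catalyst intermediate C -> free catalyst + product; capture agent + catalyst intermediate C -> trapped intermediate; 2 catalyst intermediate B -> spent catalyst
- additions bring no volume worth counting

1. product, in percent of the substrate first charged, at 15 min
2. the remedy with the largest gain of product, or "none" below 2 percentage points (amber / ochre / violet / green / blue / none)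
3. product present, with what was taken out counted in, in percent of the substrate first charged, after amber
4. product present, with what was taken out counted in, in percent of the substrate first charged, after green

Which numbers must be known well? Time matters little in the spring flask, whose readings at 12.0 min and 15.0 min are equal. Neither reagent was used up at the last spring reading: 68% of the substrate was read there, and the coupling partner follows by subtraction:

coupling partner left = 0.990 M

Capture agent was 1.00 M in both runs and is the same in the flask, so its weight cannot be read. If the plateau is a catalyst limit, the plateau in percent goes as the catalyst charge over the substrate charge, so an error of 4.84% in either charge, 0.532 mM of catalyst or 0.0484 M of substrate, moves the plateau by one scatter. The number itself follows: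

product per catalyst = plateau × substrate charged / catalyst charged = 28.2

This is the turnover allowance, the product made for each catalyst lost from the working round, the usual turnover number. Without new catalyst, the flask should stay at its plateau. With green, the end state rises:

new ceiling = plateau + allowance × catalyst added / substrate charged = 62.0%

The approach is taken from the spring flask's first 5.00 min, which gave 22%, so this reckoning expects 53.0% after green.

The forecast gave 31% (29.5% to 32.5%), chose green, and gave 31.5% (30% to 34%) after amber and 48.5% (42% to 54%) after green, below the reckoning above. In its words: “Only fresh catalyst restarts the reaction.”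

The flask gives 31.4%, best remedy green, 31.9% after amber and 54.0% after green.

    substrate + free catalyst → catalyst intermediate A (k = 0.360 /M/s, Ea = 62.0 kJ/mol)
    coupling partner + catalyst intermediate A → catalyst intermediate B (k = 1.40 /M/s, Ea = 66.0 kJ/mol)
    catalyst intermediate B ⇌ catalyst intermediate C (K = 0.320, k = 0.920 /s, Ea = 98.0 kJ/mol, ΔH = −90.0 kJ/mol)
    catalyst intermediate C → free catalyst + product (k = 3.70 /s, Ea = 72.0 kJ/mol)
    capture agent + catalyst intermediate C → trapped intermediate (k = 0.120 /M/s, Ea = 62.0 kJ/mol)
    2 catalyst intermediate B → spent catalyst (k = 0.340 /M/s, Ea = 44.0 kJ/mol)
    (constants at 90 °C)

In the flask, product stood at 12.7% at 1.50 min with 37.4% of the catalyst as trapped intermediate, and at 28.6% at 7.50 min with 83.8%. At 15.0 min free catalyst was 0.723%, with 68% of the substrate left. Green then made 20.5 product per catalyst added, against the allowance of 28.2, and stood 5.5 points above the forecast. The neighbour charged with 0.40 M of capture agent held 58.5% of product at 15.0 min with 81.4% of its catalyst trapped or spent, which is 65.4 per catalyst lost.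

The earlier runs and the new flask are simulated for an exercise, and the scatter is random.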